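**Plan**

1. Retrosynthetic cuts: first the acetate, the two phenol benzyl ethers and a temporary benzylic C4–O bond, which fold C1 and C4 into one γ-butyrolactone (ring O–C1(=O)–C2–C3–C4); then the bond between the guaiacyl ring carbon and C1'; then C1–C2 and C1–O (carbon monoxide); last C3–C4.
2. Enabling feature: C1 and C4 stand 1,4 to each other, so an oxygen bridge gives a five-membered lactone in which C1' is the terminal carbon of an exocyclic enoate on C2, C2–H is acidic, and the ring O–C4 bond lies beside the electron-rich syringyl ring.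
3. Forward order: propargylation joins C3–C4, cyclocarbonylation closes the lactone, rhodium-catalysed 1,4-arylation joins the guaiacyl ring to C1' and base funnels C2, hydride opens the ring, acetylation follows, and one hydrogenolysis removes the C4 oxygen and both benzyl groups.
4. Stereochemistry: C3 comes from (R)-but-3-yn-2-ol by chirality transfer through an allenylzinc (net inversion); C2 is set by thermodynamic equilibration trans to the C3 methyl group in the lactone; the C4 carbinol centre is temporary and ends as CH2.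

Key step: step 5

Remark: atoms are numbered as in the target chain (C1 acetoxymethyl carbon = lactone carbonyl carbon, C2, C3 methyl-bearing, C4 benzylic carbon at the syringyl ring, C1' the CH2 between C2 and the guaiacyl ring). The route is written for the anti adduct 6; any syn (C4-epimeric) material has the same C3 configuration and should converge on 13, because C4 becomes CH2 in step 8.

**Step 1**
Reactants: 1 syringaldehyde (4-hydroxy-3,5-dimethoxybenzaldehyde)
Product: 2 4-(benzyloxy)-3,5-dimethoxybenzaldehyde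
Conditions: BnBr, K2CO3, DMF, 60 °C
Reagents that add atoms: benzyl bromide, BrCc1ccccc1
Why: Williamson ether synthesis on the phenoxide masks the phenol as a benzyl ether that survives every later step and falls off in the final hydrogenolysis.

**Step 2**
Reactants: 3 (R)-but-3-yn-2-ol
Product: 4 (R)-but-3-yn-2-yl methanesulfonate
Conditions: MsCl, Et3N, CH2Cl2, −78 to 0 °C
Reagents that add atoms: methanesulfonyl chloride, CS(=O)(=O)Cl
Why: O-sulfonylation forms only the O–S bond, so the carbinol configuration is retained and the propargylic leaving group is in place.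

**Step 3**
Reactants: 2 4-(benzyloxy)-3,5-dimethoxybenzaldehyde; 4 (R)-but-3-yn-2-yl methanesulfonate
Product: 6 (1S,2S)-1-[4-(benzyloxy)-3,5-dimethoxyphenyl]-2-methylbut-3-yn-1-ol, via allenylzinc 5 (not isolated)
Conditions: Pd(OAc)2 (5 mol%), PPh3 (5 mol%), Et2Zn (3 equiv), THF, −78 to −20 °C; aq. NH4Cl
Reagents that add atoms: none
Why: Marshall–Tamaru propargylation: zerovalent palladium opens 4 by anti SN2' attack, transmetalation to zinc gives allenylzinc 5, and its addition to 2 through a closed six-membered transition state (syn SE2') should set the methyl-bearing carbon with net inversion (2S) and favour the anti (1S) carbinol.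

**Step 4**
Reactants: 6 (1S,2S)-1-[4-(benzyloxy)-3,5-dimethoxyphenyl]-2-methylbut-3-yn-1-ol
Product: 7 (4S,5S)-5-[4-(benzyloxy)-3,5-dimethoxyphenyl]-4-methyl-3-methylideneoxolan-2-one
Conditions: PdCl2 (5 mol%), PPh3 (10 mol%), SnCl2 (5 mol%), CO (8 bar), MeCN, 75 °C
Reagents that add atoms: carbon monoxide, [C-]#[O+]
Why: Palladium-catalysed cyclocarbonylation of a homopropargylic alcohol (alkoxycarbonyl complex of divalent palladium, 5-exo syn-insertion of the terminal alkyne, protonolysis) is the classical entry to α-methylene-γ-butyrolactones and touches neither stereocentre.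

**Step 5**
Reactants: 7 (4S,5S)-5-[4-(benzyloxy)-3,5-dimethoxyphenyl]-4-methyl-3-methylideneoxolan-2-one; 8 [4-(benzyloxy)-3-methoxyphenyl]boronic acid
Product: 10 (3S,4S,5S)-3-[4-(benzyloxy)-3-methoxybenzyl]-5-[4-(benzyloxy)-3,5-dimethoxyphenyl]-4-methyloxolan-2-one, via cis-epimer 9 (not isolated)
Conditions: 8 (1.5 equiv), [Rh(OH)(cod)]2 (2.5 mol%, cod = 1,5-cyclooctadiene), 1,4-dioxane/H2O 10:1, 40 °C; then solvent change to toluene, DBU (0.3 equiv), 60 °C
Reagents that add atoms: none
Why: The monovalent rhodium hydroxide takes the aryl group from 8 by transmetalation, the aryl–rhodium bond adds across the exocyclic C=C of 7 with the aryl group going to the unsubstituted CH2 terminus (the guaiacyl–C1' bond) and rhodium to C2 as an oxa-π-allyl enolate, and water protonates this enolate and returns the hydroxide catalyst. The closest known reaction type is the Hayashi–Miyaura 1,4-addition of arylboronic acids to α-substituted acrylates and α-methylene lactones with protonation of the rhodium enolate. No ring is closed. The new stereocentre C2 is not reliably set by the protonation (proton delivery anti to the C3 methyl group leads to the cis epimer 9), so it is put under thermodynamic control: DBU reversibly enolises the lactone and both C2 epimers should drain into 10, in which the arylmethyl group on C2 is trans to the methyl group on C3, so that C3 dictates C2. The step needs 1,4- instead of 1,2-addition and arylation at CH2 only, which the polarised, sterically open 1,1-disubstituted enoate secures, and it needs protonolysis to outrun β-hydride elimination and migration of the double bond into the ring (which would erase C3), which the aqueous, base-free rhodium stage secures. C3 and C4 carry no acidic hydrogen and are untouched by DBU.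

**Step 6**
Reactants: 10 (3S,4S,5S)-3-[4-(benzyloxy)-3-methoxybenzyl]-5-[4-(benzyloxy)-3,5-dimethoxyphenyl]-4-methyloxolan-2-one
Product: 11 (1S,2S,3S)-1-[4-(benzyloxy)-3,5-dimethoxyphenyl]-3-[4-(benzyloxy)-3-methoxybenzyl]-2-methylbutane-1,4-diol
Conditions: LiAlH4, THF, 0 °C to rt; work-up with H2O and aq. NaOH
Reagents that add atoms: none
Why: Hydride reduction opens the lactone to the 1,4-diol without touching a stereocentre (10 is already the stable C2 epimer), and the basic work-up avoids ionisation of the electron-rich benzylic alcohol.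

**Step 7**
Reactants: 11 (1S,2S,3S)-1-[4-(benzyloxy)-3,5-dimethoxyphenyl]-3-[4-(benzyloxy)-3-methoxybenzyl]-2-methylbutane-1,4-diol
Product: 12 (1S,2S,3S)-1-[4-(benzyloxy)-3,5-dimethoxyphenyl]-3-[4-(benzyloxy)-3-methoxybenzyl]-2-methylbutane-1,4-diyl diacetate
Conditions: Ac2O, pyridine, DMAP (cat.), CH2Cl2, 0 °C to rt
Reagents that add atoms: acetic anhydride, CC(=O)OC(C)=O
Why: DMAP-catalysed acylation installs the primary acetate of the target and turns the benzylic hydroxyl into a better leaving group for hydrogenolysis, under non-acidic conditions.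

**Step 8**
Reactants: 12 (1S,2S,3S)-1-[4-(benzyloxy)-3,5-dimethoxyphenyl]-3-[4-(benzyloxy)-3-methoxybenzyl]-2-methylbutane-1,4-diyl diacetate
Product: 13 (2S,3R)-4-(4-hydroxy-3,5-dimethoxyphenyl)-2-(4-hydroxy-3-methoxybenzyl)-3-methylbutyl acetate
Conditions: H2 (3 bar), palladium on carbon (10% Pd/C), EtOAc, rt
Reagents that add atoms: none
Why: Heterogeneous hydrogenolysis should cleave both aryl benzyl ethers and the secondary benzylic acetate beside the electron-rich ring while the primary alkyl acetate is inert; C2 and C3 are not involved and the former carbinol carbon becomes CH2.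

**Compound list**

1 | syringaldehyde (4-hydroxy-3,5-dimethoxybenzaldehyde) | COc1cc(C=O)cc(OC)c1O | starting material
2 | 4-(benzyloxy)-3,5-dimethoxybenzaldehyde | COc1cc(C=O)cc(OC)c1OCc1ccccc1 | intermediate
3 | (R)-but-3-yn-2-ol | C#C[C@@H](C)O | starting material
4 | (R)-but-3-yn-2-yl methanesulfonate | C#C[C@@H](C)OS(C)(=O)=O | intermediate
5 | (aS)-buta-1,2-dien-1-yl(ethyl)zinc, formed in the flask | CC[Zn]C([H])=[C@@]=C([H])C | intermediate
6 | (1S,2S)-1-[4-(benzyloxy)-3,5-dimethoxyphenyl]-2-methylbut-3-yn-1-ol | C#C[C@H](C)[C@H](O)c1cc(OC)c(OCc2ccccc2)c(OC)c1 | intermediate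
7 | (4S,5S)-5-[4-(benzyloxy)-3,5-dimethoxyphenyl]-4-methyl-3-methylideneoxolan-2-one | C=C1[C@H](C)[C@@H](c2cc(OC)c(OCc3ccccc3)c(OC)c2)OC1=O | intermediate
8 | [4-(benzyloxy)-3-methoxyphenyl]boronic acid | COc1cc(B(O)O)ccc1OCc1ccccc1 | starting material
9 | (3R,4S,5S)-3-[4-(benzyloxy)-3-methoxybenzyl]-5-[4-(benzyloxy)-3,5-dimethoxyphenyl]-4-methyloxolan-2-one, formed in the flask | O=C1O[C@H](c2cc(OC)c(OCc3ccccc3)c(OC)c2)[C@@H](C)[C@H]1Cc1ccc(OCc2ccccc2)c(OC)c1 | intermediate
10 | (3S,4S,5S)-3-[4-(benzyloxy)-3-methoxybenzyl]-5-[4-(benzyloxy)-3,5-dimethoxyphenyl]-4-methyloxolan-2-one | O=C1O[C@H](c2cc(OC)c(OCc3ccccc3)c(OC)c2)[C@@H](C)[C@@H]1Cc1ccc(OCc2ccccc2)c(OC)c1 | intermediate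
11 | (1S,2S,3S)-1-[4-(benzyloxy)-3,5-dimethoxyphenyl]-3-[4-(benzyloxy)-3-methoxybenzyl]-2-methylbutane-1,4-diol | COc1cc(C[C@H](CO)[C@H](C)[C@H](O)c2cc(OC)c(OCc3ccccc3)c(OC)c2)ccc1OCc1ccccc1 | intermediate
12 | (1S,2S,3S)-1-[4-(benzyloxy)-3,5-dimethoxyphenyl]-3-[4-(benzyloxy)-3-methoxybenzyl]-2-methylbutane-1,4-diyl diacetate | COc1cc(C[C@H](COC(C)=O)[C@H](C)[C@H](OC(C)=O)c2cc(OC)c(OCc3ccccc3)c(OC)c2)ccc1OCc1ccccc1 | intermediate
13 | (2S,3R)-4-(4-hydroxy-3,5-dimethoxyphenyl)-2-(4-hydroxy-3-methoxybenzyl)-3-methylbutyl acetate | COc1cc(C[C@H](COC(C)=O)[C@H](C)Cc2cc(OC)c(O)c(OC)c2)ccc1O | target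

**Step count**

Total: 8 steps. Longest linear sequence: 7 steps (steps 1, 3, 4, 5, 6, 7, 8 from syringaldehyde).

**Steps most likely to fail**

Step 5. The aryl–rhodium adduct may undergo β-hydride elimination instead of protonolysis. The exocyclic double bond of 7 may migrate into the ring before arylation, which would erase C3. The electron-rich boronic acid may protodeboronate. The fallback sets out from 7 and returns at 10, and delivers the aryl group as an organocopper nucleophile. Commercial 1-(benzyloxy)-4-bromo-2-methoxybenzene is converted with Mg in THF into [4-(benzyloxy)-3-methoxyphenyl]magnesium bromide F1. F1 is added to 7 with CuBr·SMe2 (catalytic) and Me3SiCl in THF at −78 °C, and the conjugate adduct is trapped as the silyl ketene acetal {[(4S,5S)-3-[4-(benzyloxy)-3-methoxybenzyl]-5-[4-(benzyloxy)-3,5-dimethoxyphenyl]-4-methyl-4,5-dihydrofuran-2-yl]oxy}trimethylsilane F2. Aqueous work-up hydrolyses F2 to the mixture of 9 and 10, and DBU in toluene then equilibrates it to 10.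

Step 4. The electron-rich benzylic alcohol may ionise under the Lewis-acidic carbonylation conditions, or alkyne insertion may be slow at the hindered centre. The fallback sets out from 6 and returns at 7, and builds the lactone without carbon monoxide. Hydroboration of the terminal alkyne with dicyclohexylborane and oxidation with NaBO3·4H2O gives an aldehyde that closes to the lactol (4S,5S)-5-[4-(benzyloxy)-3,5-dimethoxyphenyl]-4-methyloxolan-2-ol F3. Oxidation with PhI(OAc)2 and catalytic TEMPO gives the lactone (4S,5S)-5-[4-(benzyloxy)-3,5-dimethoxyphenyl]-4-methyloxolan-2-one F4. Deprotonation with LiN(SiMe3)2 in THF at −78 °C and aminomethylation with dimethyl(methylidene)ammonium iodide gives the Mannich base (4S,5S)-5-[4-(benzyloxy)-3,5-dimethoxyphenyl]-3-[(dimethylamino)methyl]-4-methyloxolan-2-one F5. Methyl iodide quaternises it to {[(4S,5S)-5-[4-(benzyloxy)-3,5-dimethoxyphenyl]-4-methyl-2-oxooxolan-3-yl]methyl}trimethylammonium iodide F6, which eliminates trimethylamine with aq. NaHCO3 to give 7.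

Step 8. Cleavage of the hindered benzylic C–O bond may stall once the benzyl ethers are gone. The transient quinone methide or benzylic cation may cyclise onto the guaiacyl ring, or tautomerise and scramble C3. The fallback sets out from 10 and returns at 13, and removes the benzylic oxygen by electron transfer at the lactone stage. Li in liquid NH3/THF at −78 °C, then NH4Cl, should cleave the benzylic lactone C–O bond and both benzyl ethers to give (2S,3R)-4-(4-hydroxy-3,5-dimethoxyphenyl)-2-(4-hydroxy-3-methoxybenzyl)-3-methylbutanoic acid F7. BH3·SMe2 in THF reduces the acid to (2S,3R)-4-(4-hydroxy-3,5-dimethoxyphenyl)-2-(4-hydroxy-3-methoxybenzyl)-3-methylbutan-1-ol F8. Vinyl acetate with immobilised Candida antarctica lipase B in tert-butyl methyl ether acetylates the primary alcohol and leaves the phenols free, giving 13.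

**Further compounds**

F1 | step 5 | [4-(benzyloxy)-3-methoxyphenyl]magnesium bromide | COc1cc([Mg]Br)ccc1OCc1ccccc1
F2 | step 5 | {[(4S,5S)-3-[4-(benzyloxy)-3-methoxybenzyl]-5-[4-(benzyloxy)-3,5-dimethoxyphenyl]-4-methyl-4,5-dihydrofuran-2-yl]oxy}trimethylsilane | COc1cc(CC2=C(O[Si](C)(C)C)O[C@H](c3cc(OC)c(OCc4ccccc4)c(OC)c3)[C@H]2C)ccc1OCc1ccccc1
F3 | step 4 | (4S,5S)-5-[4-(benzyloxy)-3,5-dimethoxyphenyl]-4-methyloxolan-2-ol | OC1C[C@H](C)[C@@H](c2cc(OC)c(OCc3ccccc3)c(OC)c2)O1
F4 | step 4 | (4S,5S)-5-[4-(benzyloxy)-3,5-dimethoxyphenyl]-4-methyloxolan-2-one | O=C1C[C@H](C)[C@@H](c2cc(OC)c(OCc3ccccc3)c(OC)c2)O1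
F5 | step 4 | (4S,5S)-5-[4-(benzyloxy)-3,5-dimethoxyphenyl]-3-[(dimethylamino)methyl]-4-methyloxolan-2-one | CN(C)CC1[C@H](C)[C@@H](c2cc(OC)c(OCc3ccccc3)c(OC)c2)OC1=O
F6 | step 4 | {[(4S,5S)-5-[4-(benzyloxy)-3,5-dimethoxyphenyl]-4-methyl-2-oxooxolan-3-yl]methyl}trimethylammonium iodide | C[N+](C)(C)CC1[C@H](C)[C@@H](c2cc(OC)c(OCc3ccccc3)c(OC)c2)OC1=O.[I-]
F7 | step 8 | (2S,3R)-4-(4-hydroxy-3,5-dimethoxyphenyl)-2-(4-hydroxy-3-methoxybenzyl)-3-methylbutanoic acid | COc1cc(C[C@H](C(=O)O)[C@H](C)Cc2cc(OC)c(O)c(OC)c2)ccc1O
F8 | step 8 | (2S,3R)-4-(4-hydroxy-3,5-dimethoxyphenyl)-2-(4-hydroxy-3-methoxybenzyl)-3-methylbutan-1-ol | COc1cc(C[C@H](CO)[C@H](C)Cc2cc(OC)c(O)c(OC)c2)ccc1O
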